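Picture the closed, stirred vessel of the maple flask, charged with substrate and watched in slow motion.

in all of them: temperature 25 °C

| charge | substrate | remark | time |
|---|---|---|---|
| maple | 0.020 M | the very flask that is asked about, followed so far |  |
| ash | 0.013 M | run made earlier |  |
| flask | 0.020 M |  | 8.0 d |

| run | time / d | target / % | substrate / % |
|---|---|---|---|
| maple | 0.417 | 10.6 | 5.1 |
| maple | 0.625 | 16.4 | 2.2 |
| maple | 0.833 | 20.2 | 1.5 |
| maple | 1.25 | 24.5 | 3.0 |
| maple | 2.08 | 32.0 | 1.7 |
| maple | 3.00 | 30.0 | 3.9 |
| maple | 5.00 | 33.8 | 1.5 |
| ash | 0.417 | 12.5 | 4.9 |
| ash | 1.25 | 24.5 | 2.9 |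
| ash | 2.50 | 30.2 | 3.3 |
| ash | 3.00 | 32.0 | 1.9 |
| ash | 5.00 | 34.4 | 2.9 |
| ash | 6.00 | 32.7 | 0.8 |
| ash | 8.00 | 32.9 | 3.2 |

(each reading ± 1 percentage point)

- summer: at 8.0 d raise the temperature by 10 K, then wait 2.5 d
- autumn: change nothing and wait 2.5 d more
- spring: at 8.0 d take out 90 % of the target then present, then wait 2.5 d
- dusk: at 8.0 d add substrate, 50.0 % of the amount charged, then wait 2.5 d

- removed target is counted in
- the earlier runs do not show what temperature does; that part of a forecast is a guess
- additions bring no volume worth counting

* target, in percent of the substrate first charged, at 8.0 d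
* which option adds most target ("none" when 2 percentage points or less is all one gets) (summer / autumn / spring / dusk / none)
* target present, with what was taken out counted in, in percent of the substrate first charged, after autumn
* target present, with what was taken out counted in, in percent of the substrate first charged, after spring

In the first instants the quick event is the fall of substrate: by 0.417 d the maple run reads [substrate] at 5.1 % and [target] at 10.6 %, so 84.3 % of the charge stands in something you cannot read.

In the middle [substrate] merely hovers while [target] climbs, reaching 24.5 % at 1.25 d. The ash run, with its charge of 0.013 M, reads 24.5 % at that time, so the percentages do not follow the charge and the steps behave as first order.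

At the end [target] stops climbing, and the late readings of both runs average 33.4 %. There the rate into target equals the rate out of it, so if you divide one by the other, time drops out. I call this number the plateau share: the part of all material in the vessel that target holds once those two rates are equal, at this temperature.

The climb to 24.5 % gives a relaxation constant of 1.05 d⁻¹, a half-time of 0.657 d, far shorter than 8.0 d. So I expect 33.4 % now, and the same after autumn.

Spring removes 30.1 % and leaves 3.34 % of target. The remaining material then pulls target toward 23.4 %, and in 2.5 d it closes all but 7.16 % of that gap, so my total is 52.1 %, a gain of 19 percentage points. Dusk gains 16 points, less than spring. Summer stays a guess.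

The forecast gives 33 %, 33 % after autumn, 51.5 % after spring, slightly below my figure, and names spring, reasoning that “Substrate persisting beside a flat target points to a reversible equilibrium, not exhaustion”.

The flask gives 33.3 % now, 33.3 % after autumn and 52.6 % after spring. The gains are 19 points for spring, 16 points for dusk, 7.3 points for summer and 0 points for autumn, so the best option is spring.

    target ⇌ isomer of the product B (K = 0.391, k = 0.205 h⁻¹, Ea = 86.0 kJ mol⁻¹, ΔH = −28.0 kJ mol⁻¹)
    target ⇌ isomer of the product A (K = 1.53, k = 0.0339 h⁻¹, Ea = 105 kJ mol⁻¹, ΔH = −29.0 kJ mol⁻¹)
    isomer of the product A ⇌ substrate (k = 0.0399 h⁻¹, Ea = 96.0 kJ mol⁻¹)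
    substrate ⇌ target (K = 12.0, k = 0.0107 h⁻¹, Ea = 102 kJ mol⁻¹, ΔH = −43.0 kJ mol⁻¹)
    (constants at 25 °C)

The loss of target to isomer of the product A has a forward half-life of 0.85 d, short against the 8.0 d of the flask. In the flask target stands at 32.9 % after 4.00 d and 33.3 % after 80.0 d, then beside 50.9 % of isomer of the product A: thermodynamic, not kinetic, control. Your share 33.4 % belongs to 25 °C. The repeat at 50 °C ends after 8.00 d with 15.2 % of substrate, 29.5 % of isomer of the product A, 7.77 % of isomer of the product B and 47.6 % of target, so target's share of that material is 47.6 %, larger than your 33.4 %.

The runs were computed from invented constants, and the scatter is random.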